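**Retrosynthetic overview**
- Target 17 is a butyryl-phloroglucinol core carrying two CH2-linked butyrylfilicinic acid rings. The strategy rests on this feature: in each wing ring the bridging CH2, the ring carbon bearing it and the neighbouring ring C=O are a 3-arylpropanoate ortho to a core phenol oxygen (a masked dihydrocoumarin), and the other four ring carbons, C(OH)-C(CH3)2-C(OH)=C(COPr), are a dimethylmalonyl unit bonded to C1 of pentan-2-one (a masked 3,3-dimethyl-6-propylpyran-2,4-dione).
- Two bonds are cut in each wing: from the CH2-bearing ring carbon to the C(OH) beside CMe2, and from the butyryl-bearing ring carbon to the ring C=O. This gives bis-dihydrocoumarin 8 and two molecules of pyrandione 14; no bridge is made by a formaldehyde-type coupling.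
- 8 comes from phloroglucinol 1 by butyrylation (which blocks one ring carbon) and two acrylic acid hydroarylation/lactonisations. 14 comes from the kinetic silyl enol ether of pentan-2-one and dimethylmalonyl dichloride.
- Ring order: the benzene ring is bought; lactone ring one, then lactone ring two, are fused to it; the pyrandione ring is made separately; in the last step all four oxygen heterocycles open and the two six-membered carbocycles close.

Key step: step 6

Remark on the chemistry: the target is drawn as one enol tautomer of each beta-triketone wing. The route should deliver the freely equilibrating tautomer set, and the molecule has no stereocentre and no stereogenic double bond.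

**Step 1**
Reactants: 1 phloroglucinol (benzene-1,3,5-triol); 2 butanoyl chloride
Product: 3 1-(2,4,6-trihydroxyphenyl)butan-1-one
Conditions: AlCl3 (3.5 equiv), PhNO2/CH2Cl2, 0 to 40 °C; then ice/aq. HCl
Reagents that add atoms: none
Why: Friedel-Crafts C-acylation of the strongly activated ring should stop after one acyl group because the chelated aryl ketone deactivates the ring, and this acyl group occupies the ring carbon that must not carry an arm.

**Step 2**
Reactants: 3 1-(2,4,6-trihydroxyphenyl)butan-1-one; 4 acrylic acid
Product: 6 6-butanoyl-5,7-dihydroxychroman-2-one, via ring-opened arylpropanoic acid 5 (not isolated)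
Conditions: 4 (1.1 equiv), CH3SO3H (20 mol%), toluene, reflux, Dean-Stark
Reagents that add atoms: none
Why: Acid-catalysed conjugate hydroarylation of acrylic acid (a Friedel-Crafts alkylation) at one of the two equivalent free ring carbons should give 5, which lactonises onto the flanking non-chelated phenol para to the ketone, as in the known dihydrocoumarin synthesis from phenols and acrylic acids; closure onto the other flanking phenol would leave the same propanoate arm and would converge in step 6.

**Step 3**
Reactants: 6 6-butanoyl-5,7-dihydroxychroman-2-one; 4 acrylic acid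
Product: 8 6-butanoyl-5-hydroxy-3,4,9,10-tetrahydro-2H,8H-pyrano[2,3-f]chromene-2,8-dione, via arylpropanoic acid 7 (not isolated)
Conditions: 4 (2 equiv), CH3SO3H (50 mol%), toluene, reflux, Dean-Stark
Reagents that add atoms: none
Why: The same hydroarylation and lactonisation at the last free ring carbon, which is still activated by one ortho and one para hydroxyl, should close the second lactone onto the adjacent 7-hydroxyl and leave the chelated 5-hydroxyl free.

**Step 4**
Reactants: 9 pentan-2-one
Product: 11 2-(trimethylsilyloxy)pent-1-ene, via lithium enolate 10 (not isolated)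
Conditions: LiN(iPr)2 (1.05 equiv), THF, -78 °C; Me3SiCl (1.2 equiv), -78 to 0 °C; pentane, filtration, distillation
Reagents that add atoms: chlorotrimethylsilane, C[Si](C)(C)Cl
Why: Irreversible deprotonation by the hindered amide at -78 °C removes a proton of the methyl group, and O-silylation traps this kinetic enolate as the terminal silyl enol ether.

**Step 5**
Reactants: 11 2-(trimethylsilyloxy)pent-1-ene; 12 dimethylmalonyl dichloride
Product: 14 3,3-dimethyl-6-propyl-2H-pyran-2,4(3H)-dione, via keto acid chloride 13 (not isolated)
Conditions: ZnCl2 (10 mol%), CH2Cl2/Et2O, -20 to 23 °C; volatiles removed in vacuo; short-path distillation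
Reagents that add atoms: none
Why: ZnCl2-catalysed C-acylation of the silyl enol ether at its terminal carbon by one acid chloride group should give 13, whose enol oxygen is then acylated by the second acid chloride in a six-membered closure (Effenberger-type pyranone synthesis from a malonyl dichloride), and the quaternary carbon keeps the product in the pyran-2,4-dione form.

**Step 6**
Reactants: 8 6-butanoyl-5-hydroxy-3,4,9,10-tetrahydro-2H,8H-pyrano[2,3-f]chromene-2,8-dione; 14 3,3-dimethyl-6-propyl-2H-pyran-2,4(3H)-dione (2.2 equiv)
Product: 17 1-{3,5-bis[(5-butanoyl-2,4-dihydroxy-3,3-dimethyl-6-oxocyclohexa-1,4-dien-1-yl)methyl]-2,4,6-trihydroxyphenyl}butan-1-one (target CNP0287270.0), via trilithium bis-enolate 15 (not isolated), via bis-adduct 16 (not isolated)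
Conditions: LiN(iPr)2 (3.1 equiv), THF, -78 °C, 30 min; 14 (2.2 equiv), -78 °C, 1 h; LiN(SiMe3)2 (2.2 equiv), -78 to 0 °C; 1 M HCl, 0 °C
Reagents that add atoms: none
Why: Proposed new method: LiN(iPr)2 should take the phenol proton and then, under kinetic control, one alpha-proton of each aryl lactone to give 15, whose two lactone enolates attack C2 of 14, the enol-ester carbonyl of a vinylogous anhydride; collapse of each tetrahedral adduct expels the enol oxygen and opens the pyrandione to a 1,3-diketonate, which gives 16 as its polyanion. LiN(SiMe3)2 is then added because each new methine between lactone and ketone carbonyl is acidic and would otherwise quench the second lactone enolate; on warming, each arm loses the aryl oxide, either by E1cB to an acylketene or by direct addition-elimination at the aryl ester where the methine is still protonated, as the butyryl-bearing diketonate carbon bonds to the former lactone carbonyl carbon. Both carbocycles close in the 6-(enolexo)-exo-trig mode (6-exo-dig at the ketene carbon on the E1cB path), helped by the gem-dimethyl group, and the four heterocycles open to release two core phenoxides; no stereocentre remains, since the two transient alpha-stereocentres of 16 become enol carbons. The closest known reaction types are the crossed Claisen acylation of lactone lithium enolates by anhydrides and enol esters, the E1cB acyl transfer of aryl beta-keto esters through acylketenes, the Dieckmann-type base-induced conversion of 6-(2-oxoalkyl)pyranones into acylphloroglucinols and the O-to-C acyl shift of enol esters to 2-acylcyclohexane-1,3-diones. The step needs enolisation of the lactones and not of the butyryl ketone, and attack at C2 of 14 and not at C4 or C6: the ketone is conjugated to the ortho lithium phenoxide (a chelated vinylogous carboxylate), which lowers both its alpha-acidity and its electrophilicity, whereas the aryl lactones are the more acidic esters and are deprotonated fast at -78 °C; C2 is the only anhydride-like carbonyl of 14 and addition at the C4 ketone is a reversible aldol. The doubly stabilised triketonate is the thermodynamic sink, so an O-acylated enol lactone formed in the closure can still pass on to the C-acylated ring.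

**Compound list**
1 | phloroglucinol (benzene-1,3,5-triol) | Oc1cc(O)cc(O)c1 | starting material
2 | butanoyl chloride | CCCC(=O)Cl | starting material
3 | 1-(2,4,6-trihydroxyphenyl)butan-1-one | CCCC(=O)c1c(O)cc(O)cc1O | intermediate
4 | acrylic acid | C=CC(=O)O | starting material
5 | 3-(3-butanoyl-2,4,6-trihydroxyphenyl)propanoic acid | CCCC(=O)c1c(O)cc(O)c(CCC(=O)O)c1O | intermediate
6 | 6-butanoyl-5,7-dihydroxychroman-2-one | CCCC(=O)c1c(O)c2CCC(=O)Oc2cc1O | intermediate
7 | 3-(6-butanoyl-5,7-dihydroxy-2-oxochroman-8-yl)propanoic acid | CCCC(=O)c1c(O)c2CCC(=O)Oc2c(CCC(=O)O)c1O | intermediate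
8 | 6-butanoyl-5-hydroxy-3,4,9,10-tetrahydro-2H,8H-pyrano[2,3-f]chromene-2,8-dione (benzene ring with two fused six-membered lactones, one free chelated OH and the butanoyl group) | CCCC(=O)c1c(O)c2CCC(=O)Oc2c2CCC(=O)Oc12 | intermediate
9 | pentan-2-one | CCCC(C)=O | starting material
10 | lithium pent-1-en-2-olate | [Li+].[O-]C(=C)CCC | intermediate
11 | 2-(trimethylsilyloxy)pent-1-ene | C=C(CCC)O[Si](C)(C)C | intermediate
12 | dimethylmalonyl dichloride | CC(C)(C(=O)Cl)C(=O)Cl | starting material
13 | 2,2-dimethyl-3,5-dioxooctanoyl chloride | CCCC(=O)CC(=O)C(C)(C)C(=O)Cl | intermediate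
14 | 3,3-dimethyl-6-propyl-2H-pyran-2,4(3H)-dione | CCCC1=CC(=O)C(C)(C)C(=O)O1 | intermediate
15 | trilithium salt of 8 (phenoxide and two lactone enolates) | [Li+].[Li+].[Li+].CCCC(=O)c1c([O-])c2CC=C([O-])Oc2c2CC=C([O-])Oc12 | intermediate
16 | 6-butanoyl-3,9-bis(2,2-dimethyl-3,5-dioxooctanoyl)-5-hydroxy-3,4,9,10-tetrahydro-2H,8H-pyrano[2,3-f]chromene-2,8-dione (mixture of diastereomers at the two lactone alpha-carbons) | CCCC(=O)c1c(O)c2CC(C(=O)C(C)(C)C(=O)CC(=O)CCC)C(=O)Oc2c2CC(C(=O)C(C)(C)C(=O)CC(=O)CCC)C(=O)Oc12 | intermediate
17 | 1-{3,5-bis[(5-butanoyl-2,4-dihydroxy-3,3-dimethyl-6-oxocyclohexa-1,4-dien-1-yl)methyl]-2,4,6-trihydroxyphenyl}butan-1-one (CNP0287270.0; no stereocentre) | CCCC(=O)C1=C(O)C(C)(C)C(O)=C(Cc2c(O)c(CC3=C(O)C(C)(C)C(O)=C(C(=O)CCC)C3=O)c(O)c(C(=O)CCC)c2O)C1=O | target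

**Step count**
Total: 6 steps. Longest linear sequence: 4 steps (steps 1, 2, 3, 6); the pyrandione branch (steps 4, 5) joins at step 6.

**Steps most likely to fail**

Step 6 (the one step proposed as new chemistry). Several processes could divert it:
- deprotonation at the butyryl alpha-carbon in place of a lactone alpha-carbon;
- proton transfer from the first-formed adduct to the second lactone enolate, so that only one arm is acylated;
- conjugate addition-elimination at C6 of the pyrandione in place of attack at C2;
- retro-Michael cleavage of the product polyanion at a bridging CH2 if it is left in base.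

The fallback uses the known formaldehyde bridge formation; it sets out from 3 and comes back at 17. Twofold C-methylation of 3 (MeI 2.2 equiv, NaOCH3, CH3OH, 0 to 23 °C) should give 2-butanoyl-3,5-dihydroxy-4,4-dimethylcyclohexa-2,5-dien-1-one (butyrylfilicinic acid) F1. Condensation of 3 (1 equiv) with F1 (2 equiv) and aqueous formaldehyde (2 equiv) in dilute aqueous KOH at 23 °C, short contact time, then acidification and chromatography to remove the methylene-bis homodimers, should give 17.

Step 3. Alkylation at the last, partly deactivated ring carbon may be slow, which leaves room for oligomerisation of acrylic acid and for acid-induced loss or migration of the butyryl group. The fallback replaces alkene hydroarylation by alkyne hydroarylation and hydrogenation; it sets out from 6 and comes back at 8. Propiolic acid with Pd(OAc)2 (5 mol%) in CF3CO2H/CH2Cl2 at 23 °C should annulate the free ring carbon and the 7-hydroxyl to the coumarin-type lactone 6-butanoyl-5-hydroxy-3,4-dihydro-2H,8H-pyrano[2,3-f]chromene-2,8-dione F2. Hydrogenation (H2, 1 atm, Pd/C, EtOAc, 23 °C) should then saturate the pyranone C=C to give 8.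

Step 5. HCl may desilylate or isomerise the kinetic enol ether before it is acylated, acylation by the hindered acid chloride may be sluggish, and the enol lactone may be ring-opened by moisture during isolation. The fallback builds the chain by enolate acylations and closes the ring by cyclodehydration; it sets out from butanoyl chloride 2 and purchased tert-butyl acetoacetate and comes back at 14. Double C-methylation (MeI, K2CO3, acetone, reflux) should give tert-butyl 2,2-dimethyl-3-oxobutanoate F3. Its only possible enolate (LiN(SiMe3)2, 2.2 equiv, THF, -78 °C) is acylated by 2 to give tert-butyl 2,2-dimethyl-3,5-dioxooctanoate F4. CF3CO2H/(CF3CO)2O in CH2Cl2 at 0 to 23 °C should cleave the tert-butyl ester to 2,2-dimethyl-3,5-dioxooctanoic acid F5 and cyclodehydrate it at once to 14.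

**Further compounds**
F1 | step 6 | 2-butanoyl-3,5-dihydroxy-4,4-dimethylcyclohexa-2,5-dien-1-one (butyrylfilicinic acid) | CCCC(=O)C1=C(O)C(C)(C)C(O)=CC1=O
F2 | step 3 | 6-butanoyl-5-hydroxy-3,4-dihydro-2H,8H-pyrano[2,3-f]chromene-2,8-dione | CCCC(=O)c1c(O)c2CCC(=O)Oc2c2C=CC(=O)Oc12
F3 | step 5 | tert-butyl 2,2-dimethyl-3-oxobutanoate | CC(=O)C(C)(C)C(=O)OC(C)(C)C
F4 | step 5 | tert-butyl 2,2-dimethyl-3,5-dioxooctanoate | CCCC(=O)CC(=O)C(C)(C)C(=O)OC(C)(C)C
F5 | step 5 | 2,2-dimethyl-3,5-dioxooctanoic acid | CCCC(=O)CC(=O)C(C)(C)C(=O)O
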